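**Retrosynthetic overview**
- Feature: in ring C the C4 ketone is bonded to aryl carbon C4a (whose neighbour C5 carries the hydroxyl peri to the carbonyl) and to the C3 methylene, while O1 already joins C8a to the phenyl-bearing C2. Ring C is therefore the adduct of a salicylaldehyde C–H bond across an O1-bound 1-phenylvinyl group.
- Last disconnection: the O7–H bond, from its methoxymethyl (MOM) ether.
- Key disconnection: C3–C4 and C2–H, by enantioselective rhodium-catalysed intramolecular hydroacylation. It closes ring C (the only ring made; rings A and B are bought) and sets C2.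
- Precursor: O1–C2 by copper-catalysed coupling of one salicylaldehyde hydroxyl with α-bromostyrene, after MOM protection of O7 and C-prenylation of 2,4,6-trihydroxybenzaldehyde at the future C6 and C8.

Key step: step 4

Assumption: the target is the (2S) enantiomer as drawn; which antipode of the bisphosphine gives 2S cannot be predicted with confidence and is to be fixed in the first experiments (both antipodes are commercial). "Prenyl" means 3-methylbut-2-en-1-yl.

Step 1
Reactants: 1 2,4,6-trihydroxybenzaldehyde; 2 prenyl bromide
Product: 3 2,4,6-trihydroxy-3,5-diprenylbenzaldehyde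
Conditions: prenyl bromide (2.2 equiv), 10% aq. KOH, 0 °C to rt
Reagents that add atoms: prenyl bromide, CC(C)=CCBr
Why: Base-mediated C-alkylation of a phloroglucinol-type phenolate, as used for acylphloroglucinols: in water the ambident phenolate reacts at carbon, and C3 and C5 are the only free ring carbons, so two equivalents of the allylic bromide should give the 3,5-diprenyl compound, with over-alkylated and O-alkylated material removed by chromatography.

Step 2
Reactants: 3 2,4,6-trihydroxy-3,5-diprenylbenzaldehyde; 4 chloromethyl methyl ether (MOMCl)
Product: 5 2,6-dihydroxy-4-(methoxymethoxy)-3,5-diprenylbenzaldehyde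
Conditions: MOMCl (1.05 equiv), K2CO3 (1.1 equiv), acetone, 0 °C to rt
Reagents that add atoms: chloromethyl methyl ether, COCCl
Why: Williamson-type O-alkylation (MOM protection) in which the 4-hydroxyl, para to the formyl group and not tied up in a hydrogen bond to the carbonyl, is the most acidic phenol and should be alkylated selectively by one equivalent of the small, reactive chloride.

Step 3
Reactants: 5 2,6-dihydroxy-4-(methoxymethoxy)-3,5-diprenylbenzaldehyde; 6 α-bromostyrene
Product: 7 2-hydroxy-4-(methoxymethoxy)-3,5-diprenyl-6-[(1-phenylvinyl)oxy]benzaldehyde (achiral)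
Conditions: α-bromostyrene (1.1 equiv), CuI (10 mol%), N,N-dimethylglycine hydrochloride (30 mol%), Cs2CO3 (2 equiv), 1,4-dioxane, 90 °C; chromatography on Et3N-deactivated silica
Reagents that add atoms: α-bromostyrene, C=C(Br)c1ccccc1
Why: Ullmann-type coupling of a phenol with an alkenyl bromide under monovalent copper catalysis; the two ortho hydroxyls are equivalent, so the first coupling has no regiochemical issue, and the remaining hydroxyl, then locked in the hydrogen bond to the formyl group and more crowded, should react more slowly, so that a slight excess of bromide gives the mono-ether.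

Step 4
Reactants: 7 2-hydroxy-4-(methoxymethoxy)-3,5-diprenyl-6-[(1-phenylvinyl)oxy]benzaldehyde
Product: 8 (2S)-5-hydroxy-7-(methoxymethoxy)-6,8-diprenyl-2-phenylchroman-4-one
Conditions: [Rh(cod)OMe]2 (2.5 mol%), DTBM-SEGPHOS (5.5 mol%, the enantiomer that delivers 2S), toluene, 60 °C, argon
Reagents that add atoms: none
Why: Proposed new method: the rhodium methoxide should take up the free ortho hydroxyl (the future C5–OH) as a phenolate, monovalent rhodium should insert into the neighbouring aldehyde C–H bond to give a five-membered O,C-chelated acyl hydride of trivalent rhodium, the 1-phenylvinyl ether should insert into Rh–H with hydride going to the oxygen-bearing carbon (future C2) and rhodium to the terminal carbon (future C3), and C3–C4 reductive elimination from the seven-membered rhodacycle should release the ketone and return the catalyst. The closest known reaction types are the rhodium/bisphosphine-catalysed enantioselective cyclisation of 4-substituted pent-4-enals to 3-substituted cyclopentanones and the phenolate-assisted intermolecular hydroacylation of alkenes with salicylaldehydes; closure of a six-membered ring onto an aryl 1-arylvinyl ether has not been shown. Ring C closes in a net 6-endo-trig sense, the acyl carbon bonding to the terminal alkene carbon so that both alkene carbons end up in the ring. C2 is created only by C–H bond formation on an achiral substrate, and its configuration is set by the chiral bisphosphine, which distinguishes the two faces of the 1,1-disubstituted enol ether at hydride insertion. The step needs six-ring over five-ring (coumaranone) closure, which the preference for a primary alkyl rhodium over a tertiary benzylic α-oxy alkyl rhodium should secure, and hydroacylation over decarbonylation, which the phenolate chelate should secure by holding the acyl hydride; the prenyl groups sit meta to the formyl group, cannot reach the acyl rhodium and bind poorly as trisubstituted alkenes.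

Step 5
Reactants: 8 (2S)-5-hydroxy-7-(methoxymethoxy)-6,8-diprenyl-2-phenylchroman-4-one
Product: 9 (2S)-5,7-dihydroxy-6,8-diprenyl-2-phenylchroman-4-one (target)
Conditions: HCl (1.25 M in MeOH), 0 °C to rt
Reagents that add atoms: none
Why: Acid-catalysed acetal exchange with methanol (MOM cleavage) should free the 7-hydroxyl under conditions mild enough to leave the prenyl groups uncyclised and C2 untouched, since ring opening to the chalcone, the usual racemisation path of flavanones, is a base-promoted process.

**Compound list**
1 | 2,4,6-trihydroxybenzaldehyde | O=Cc1c(O)cc(O)cc1O | starting material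
2 | prenyl bromide (1-bromo-3-methylbut-2-ene) | CC(C)=CCBr | starting material
3 | 2,4,6-trihydroxy-3,5-diprenylbenzaldehyde | O=Cc1c(O)c(CC=C(C)C)c(O)c(CC=C(C)C)c1O | intermediate
4 | chloromethyl methyl ether (MOMCl) | COCCl | starting material
5 | 2,6-dihydroxy-4-(methoxymethoxy)-3,5-diprenylbenzaldehyde | O=Cc1c(O)c(CC=C(C)C)c(OCOC)c(CC=C(C)C)c1O | intermediate
6 | α-bromostyrene ((1-bromovinyl)benzene) | C=C(Br)c1ccccc1 | starting material
7 | 2-hydroxy-4-(methoxymethoxy)-3,5-diprenyl-6-[(1-phenylvinyl)oxy]benzaldehyde | C=C(Oc1c(CC=C(C)C)c(OCOC)c(CC=C(C)C)c(O)c1C=O)c1ccccc1 | intermediate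
8 | (2S)-5-hydroxy-7-(methoxymethoxy)-6,8-diprenyl-2-phenylchroman-4-one | CC(C)=CCc1c(OCOC)c(CC=C(C)C)c2c(c1O)C(=O)C[C@@H](c1ccccc1)O2 | intermediate
9 | (2S)-5,7-dihydroxy-6,8-diprenyl-2-phenylchroman-4-one | CC(C)=CCc1c(O)c(CC=C(C)C)c2c(c1O)C(=O)C[C@@H](c1ccccc1)O2 | target

Total step count: 5. Longest linear sequence: 5 steps (from 1).

**Steps most likely to fail**

1. Step 4 (the untested key step). The acyl rhodium may decarbonylate, reductive elimination from the seven-membered rhodacycle may stall, facial selection at the enol ether may be poor, or the enol ether may be hydrolysed by traces of water. The fallback uses known chemistry, sets out from 5 and comes back at 8.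
   - Addition of HC≡CMgBr (excess, THF, 0 °C) to the aldehyde should give 1-[2,6-dihydroxy-4-(methoxymethoxy)-3,5-diprenylphenyl]prop-2-yn-1-ol F1 (racemic carbinol, oxidised next).
   - MnO2 in CH2Cl2 should give the ynone 1-[2,6-dihydroxy-4-(methoxymethoxy)-3,5-diprenylphenyl]prop-2-yn-1-one F2.
   - Diethylamine in ethanol (amine conjugate addition, then 6-endo ring closure with return of the amine) should give 5-hydroxy-7-(methoxymethoxy)-6,8-diprenyl-4H-chromen-4-one F3.
   - Enantioselective 1,4-addition of phenylboronic acid to this chromone should give 8. Suitable catalysts are Pd(OCOCF3)2 with a tert-butyl pyridine-oxazoline ligand (NH4PF6, water, 1,2-dichloroethane, 60 °C) or a rhodium hydroxide complex of a chiral bisphosphine (Hayashi–Miyaura type); this is an established way to 2-arylchroman-4-ones, and the ligand antipode is chosen for 2S.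

2. Step 3. C–O coupling at a phenoxide that is substituted at both ortho positions and chelates copper may be slow, the bromide may lose HBr to give phenylacetylene, and a second vinylation may compete. The fallback sets out from 5 and comes back at 7.
   - Mitsunobu etherification of one hydroxyl with 2-bromo-1-phenylethanol (PPh3, DIAD, THF, 0 °C to rt) should give 2-(2-bromo-1-phenylethoxy)-6-hydroxy-4-(methoxymethoxy)-3,5-diprenylbenzaldehyde F4 (racemic; the centre is destroyed next).
   - Anti elimination of HBr with KOtBu (2.2 equiv, THF, 0 °C) should give 7; the benzylic hydrogen is the only β-hydrogen, so only the 1-phenylvinyl ether can form.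

3. Step 1. Alkylation may run on to geminal diprenyl, dearomatised products or go to oxygen, leaving little of the 3,5-diprenyl compound. The fallback replaces steps 1 and 2, sets out from 1 and comes back at 5.
   - MOMCl (1 equiv) with N,N-diisopropylethylamine in CH2Cl2 should protect the unhindered, most acidic 4-hydroxyl and give 2,6-dihydroxy-4-(methoxymethoxy)benzaldehyde F5.
   - Copper-catalysed O-alkylation of both hydroxyls with 3-chloro-3-methylbut-1-yne (CuCl2 cat., DBU, MeCN, 0 °C) should give 4-(methoxymethoxy)-2,6-bis[(2-methylbut-3-yn-2-yl)oxy]benzaldehyde F6.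
   - Semihydrogenation (H2, Pd/CaCO3 poisoned with Pb(OAc)2, quinoline, EtOAc) should give 4-(methoxymethoxy)-2,6-bis[(2-methylbut-3-en-2-yl)oxy]benzaldehyde F7.
   - A double aromatic Claisen rearrangement (N,N-diethylaniline, 120 °C) should move each 1,1-dimethylallyl group to the one free ortho carbon with allylic inversion, placing the prenyl groups at C3 and C5 and giving 5.

**Further compounds**
F1 | step 4 | 1-[2,6-dihydroxy-4-(methoxymethoxy)-3,5-diprenylphenyl]prop-2-yn-1-ol | C#CC(O)c1c(O)c(CC=C(C)C)c(OCOC)c(CC=C(C)C)c1O
F2 | step 4 | 1-[2,6-dihydroxy-4-(methoxymethoxy)-3,5-diprenylphenyl]prop-2-yn-1-one | C#CC(=O)c1c(O)c(CC=C(C)C)c(OCOC)c(CC=C(C)C)c1O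
F3 | step 4 | 5-hydroxy-7-(methoxymethoxy)-6,8-diprenyl-4H-chromen-4-one | CC(C)=CCc1c(OCOC)c(CC=C(C)C)c2occc(=O)c2c1O
F4 | step 3 | 2-(2-bromo-1-phenylethoxy)-6-hydroxy-4-(methoxymethoxy)-3,5-diprenylbenzaldehyde | O=Cc1c(O)c(CC=C(C)C)c(OCOC)c(CC=C(C)C)c1OC(CBr)c1ccccc1
F5 | step 1 | 2,6-dihydroxy-4-(methoxymethoxy)benzaldehyde | O=Cc1c(O)cc(OCOC)cc1O
F6 | step 1 | 4-(methoxymethoxy)-2,6-bis[(2-methylbut-3-yn-2-yl)oxy]benzaldehyde | O=Cc1c(OC(C)(C)C#C)cc(OCOC)cc1OC(C)(C)C#C
F7 | step 1 | 4-(methoxymethoxy)-2,6-bis[(2-methylbut-3-en-2-yl)oxy]benzaldehyde | O=Cc1c(OC(C)(C)C=C)cc(OCOC)cc1OC(C)(C)C=C
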